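**Plan**

- Retrosynthesis: the two CH2OH groups go back to a C3 ester and a C2 silyloxymethyl group. The tetralin is then opened by cutting C3–C4 and C4–C4a, which releases C4 as formaldehyde and leaves a malonate on C3. Last, C2–C3 (malonate on the α-carbon of an aldehyde) and C1–aryl (arylboronic acid on a cinnamaldehyde) are cut.
- Enabling feature (tetralin numbering, aryl on C1): C4 is a lone CH2 between C3 and the aromatic carbon C4a. C4a is para to the C7 phenol, whose two ortho carbons C6 and C8 carry OMe, so formaldehyde can enter that ring only at C4a.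
- Forward: the chain C1–C2–C3 is joined first (conjugate addition, then α-malonylation). The saturated ring of the tetralin, the only ring made, arises last by the formaldehyde annulation; decarboxylation, reduction and deprotection finish.
- Stereochemistry: C1 (S) from a Rh/chiral-diene conjugate addition, C2 (R) from an imidazolidinone-controlled α-alkylation, C3 (R) by base equilibration of the ester to the position trans to C2.

Key step: step 9

Assumption: the enantiomer of the diene ligand (step 5) and of the imidazolidinone (step 6) is the one that gives 1S and 2R (for step 6 expected to be the (2R,5S) catalyst, by analogy with unbranched aldehydes); both enantiomers of each are available. Tetralin compounds are numbered as in the plan.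

**Route**

Step 1
Reactants: 1 2,6-dimethoxyphenol
Product: 2 tert-butyl(2,6-dimethoxyphenoxy)dimethylsilane
Conditions: TBSCl, imidazole, DMF, 25 °C
Reagents that add atoms: tert-butyldimethylsilyl chloride, CC(C)(C)[Si](C)(C)Cl
Why: Silyl ether formation masks the future C7 oxygen as an aryl silyl ether that tolerates halogen–lithium exchange and can later be cleaved by mild base without touching an alkyl silyl ether or a benzyl ether.

Step 2
Reactants: 2 tert-butyl(2,6-dimethoxyphenoxy)dimethylsilane
Product: 3 (3-bromo-2,6-dimethoxyphenoxy)(tert-butyl)dimethylsilane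
Conditions: NBS, MeCN, 0 → 25 °C
Reagents that add atoms: N-bromosuccinimide, O=C1CCC(=O)N1Br
Why: Electrophilic aromatic bromination should go para to one methoxy group and ortho to the other, because the silyloxy group twisted between two ortho substituents donates little, the same pattern as bromination of 1,2,3-trimethoxybenzene at C4.

Step 3
Reactants: 3 (3-bromo-2,6-dimethoxyphenoxy)(tert-butyl)dimethylsilane
Product: 6 [3-(tert-butyldimethylsilyloxy)-2,4-dimethoxyphenyl]boronic acid, via aryllithium 4 (not isolated), via lithium arylborate 5 (not isolated)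
Conditions: n-BuLi, THF, −78 °C; B(OiPr)3, −78 → 0 °C; 1 M HCl work-up
Reagents that add atoms: triisopropyl borate, CC(C)OB(OC(C)C)OC(C)C; water, O
Why: Bromine–lithium exchange followed by borylation with a trialkyl borate and hydrolysis is the standard route to arylboronic acids, and the aryllithium is meta to the silyloxy group, so no silyl migration can occur.

Step 4
Reactants: 7 coniferaldehyde
Product: 8 (E)-3-(4-benzyloxy-3-methoxyphenyl)prop-2-enal
Conditions: BnBr, K2CO3, DMF, 25 °C
Reagents that add atoms: benzyl bromide, BrCc1ccccc1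
Why: Williamson ether synthesis on the phenol gives a benzyl ether that lasts until the final hydrogenolysis and keeps the guaiacyl ring from reacting with formaldehyde in step 9.

Step 5
Reactants: 6 [3-(tert-butyldimethylsilyloxy)-2,4-dimethoxyphenyl]boronic acid; 8 (E)-3-(4-benzyloxy-3-methoxyphenyl)prop-2-enal
Product: 9 (3S)-3-(4-benzyloxy-3-methoxyphenyl)-3-[3-(tert-butyldimethylsilyloxy)-2,4-dimethoxyphenyl]propanal
Conditions: [RhCl(C2H4)2]2 (1.5 mol %), chiral bicyclo[2.2.2]octa-2,5-diene ligand (3.3 mol %), KOH (0.2 equiv), dioxane/H2O 10:1, 30–50 °C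
Reagents that add atoms: none
Why: Rhodium/chiral-diene-catalysed 1,4-addition of an arylboronic acid to a cinnamaldehyde (Hayashi–Miyaura reaction) gives 3,3-diarylpropanals, the diene ligand favouring 1,4- over 1,2-addition and steering the aryl–rhodium species to one face of the enal, which sets C1 as S.

Step 6
Reactants: 9 (3S)-3-(4-benzyloxy-3-methoxyphenyl)-3-[3-(tert-butyldimethylsilyloxy)-2,4-dimethoxyphenyl]propanal; 10 dimethyl bromomalonate
Product: 12 dimethyl 2-[(1S,2R)-1-(4-benzyloxy-3-methoxyphenyl)-1-[3-(tert-butyldimethylsilyloxy)-2,4-dimethoxyphenyl]-3-hydroxypropan-2-yl]malonate, via aldehyde 11 (not isolated)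
Conditions: trans-2-tert-butyl-3,5-dimethylimidazolidin-4-one·TfOH (20 mol %), Ru(bpy)3Cl2 (0.5 mol %), 2,6-lutidine, DMF, visible light, 23 °C; then NaBH4, MeOH, −20 °C, AcOH quench
Reagents that add atoms: none
Why: Photoredox organocatalytic α-alkylation of an aldehyde: the enamine formed with the imidazolidinone traps the electrophilic malonyl radical released from 10 on its unshielded face, which sets C2 as R under catalyst control (the two aryl groups on C1 are too alike to exert much substrate bias), and borohydride reduction of the crude aldehyde at low temperature forestalls epimerisation.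

Step 7
Reactants: 12 dimethyl 2-[(1S,2R)-1-(4-benzyloxy-3-methoxyphenyl)-1-[3-(tert-butyldimethylsilyloxy)-2,4-dimethoxyphenyl]-3-hydroxypropan-2-yl]malonate
Product: 13 dimethyl 2-[(1S,2R)-1-(4-benzyloxy-3-methoxyphenyl)-3-(tert-butyldimethylsilyloxy)-1-[3-(tert-butyldimethylsilyloxy)-2,4-dimethoxyphenyl]propan-2-yl]malonate
Conditions: TBSCl, imidazole, DMF, 0 °C, directly on crude 12
Reagents that add atoms: tert-butyldimethylsilyl chloride, CC(C)(C)[Si](C)(C)Cl
Why: Imidazole-promoted silyl ether formation on the primary alcohol, run at once after the reduction, keeps the γ-hydroxy malonate from lactonising and gives an ether stable to methoxide, hot DMSO and LiAlH4.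

Step 8
Reactants: 13 dimethyl 2-[(1S,2R)-1-(4-benzyloxy-3-methoxyphenyl)-3-(tert-butyldimethylsilyloxy)-1-[3-(tert-butyldimethylsilyloxy)-2,4-dimethoxyphenyl]propan-2-yl]malonate
Product: 14 dimethyl 2-[(1S,2R)-1-(4-benzyloxy-3-methoxyphenyl)-3-(tert-butyldimethylsilyloxy)-1-(3-hydroxy-2,4-dimethoxyphenyl)propan-2-yl]malonate
Conditions: K2CO3, MeOH, 25 °C
Reagents that add atoms: none
Why: Selective solvolysis of the aryl silyl ether: methoxide attacks silicon and expels the phenoxide, a far better leaving group than a primary alkoxide, so the alkyl silyl ether, the benzyl ether and the methyl esters should stay intact.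

Step 9
Reactants: 14 dimethyl 2-[(1S,2R)-1-(4-benzyloxy-3-methoxyphenyl)-3-(tert-butyldimethylsilyloxy)-1-(3-hydroxy-2,4-dimethoxyphenyl)propan-2-yl]malonate; 15 formaldehyde (as paraformaldehyde)
Product: 18 dimethyl (1S,2R)-1-(4-benzyloxy-3-methoxyphenyl)-2-[(tert-butyldimethylsilyloxy)methyl]-7-hydroxy-6,8-dimethoxytetralin-3,3-dicarboxylate, via hydroxymethylphenol 16 (not isolated), via quinone methide 17 (not isolated)
Conditions: (CH2O)n (3 equiv), NaOMe (2.5 equiv), MeOH, 25 → 60 °C
Reagents that add atoms: none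
Why: Proposed new method: the phenoxide of 14 is C-hydroxymethylated by formaldehyde at C4a, para to O− (Lederer–Manasse reaction), to give 16; loss of hydroxide then gives p-quinone methide 17 with C4 as its exocyclic carbon, and the malonate anion held on C2 adds to C4 in a 1,6-conjugate addition that restores the aromatic ring. The closest known chemistry is the base-mediated three-component alkylation of 2,6-disubstituted phenols with formaldehyde and CH-acids and the 1,6-addition of malonates to p-quinone methides; what is new is running both bond formations intramolecularly in one flask as an annulation. The six-membered ring closes in a 6-endo-trig mode, the attacked C4=C4a double bond lying inside the new ring. No stereocentre is created, because C3 becomes a quaternary carbon with two identical ester groups, and C1 and C2 carry no acidic hydrogen. The step needs site selectivity for C4a, which the substrate secures because both carbons ortho to the phenol oxygen carry OMe and C5 is meta to it, and chemoselectivity over the guaiacyl ring, which as a benzyl ether is not activated towards formaldehyde; aldol addition of formaldehyde at the tertiary malonate carbon cannot dehydrate and reverts.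

Step 10
Reactants: 18 dimethyl (1S,2R)-1-(4-benzyloxy-3-methoxyphenyl)-2-[(tert-butyldimethylsilyloxy)methyl]-7-hydroxy-6,8-dimethoxytetralin-3,3-dicarboxylate
Product: 19 methyl (1S,2R)-1-(4-benzyloxy-3-methoxyphenyl)-2-[(tert-butyldimethylsilyloxy)methyl]-7-hydroxy-6,8-dimethoxytetralin-3-carboxylate, mixture of C3 epimers
Conditions: LiCl, H2O, DMSO, 150 °C
Reagents that add atoms: none
Why: Krapcho dealkoxycarbonylation: chloride demethylates one ester, the carboxylate loses CO2 and the ester enolate is protonated by water, which leaves one ester on C3 while the silyl ether, phenol and benzyl ether should survive the neutral conditions.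

Step 11
Reactants: 19 methyl (1S,2R)-1-(4-benzyloxy-3-methoxyphenyl)-2-[(tert-butyldimethylsilyloxy)methyl]-7-hydroxy-6,8-dimethoxytetralin-3-carboxylate, mixture of C3 epimers
Product: 20 methyl (1S,2R,3R)-1-(4-benzyloxy-3-methoxyphenyl)-2-[(tert-butyldimethylsilyloxy)methyl]-7-hydroxy-6,8-dimethoxytetralin-3-carboxylate
Conditions: NaOMe, MeOH, 65 °C
Reagents that add atoms: none
Why: Base-mediated epimerisation through the ester enolate: C3 is the only enolisable stereocentre, so methoxide should move the ester to the position trans to the C2 substituent with both groups equatorial, the cis-to-trans equilibration used for 2,3-disubstituted aryltetralin esters, while C1 and C2 cannot epimerise.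

Step 12
Reactants: 20 methyl (1S,2R,3R)-1-(4-benzyloxy-3-methoxyphenyl)-2-[(tert-butyldimethylsilyloxy)methyl]-7-hydroxy-6,8-dimethoxytetralin-3-carboxylate
Product: 21 (1S,2R,3R)-1-(4-benzyloxy-3-methoxyphenyl)-2-[(tert-butyldimethylsilyloxy)methyl]-3-(hydroxymethyl)-6,8-dimethoxytetralin-7-ol
Conditions: LiAlH4, THF, 0 °C
Reagents that add atoms: none
Why: Hydride reduction of the ester to the primary alcohol with LiAlH4 removes the last enolisable position, and the silyl and benzyl ethers are inert to the reagent.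

Step 13
Reactants: 21 (1S,2R,3R)-1-(4-benzyloxy-3-methoxyphenyl)-2-[(tert-butyldimethylsilyloxy)methyl]-3-(hydroxymethyl)-6,8-dimethoxytetralin-7-ol
Product: 22 (1S,2R,3R)-1-(4-benzyloxy-3-methoxyphenyl)-2,3-bis(hydroxymethyl)-6,8-dimethoxytetralin-7-ol
Conditions: TBAF, THF, 25 °C
Reagents that add atoms: none
Why: Fluoride-mediated desilylation, driven by the strong Si–F bond, frees the C2 hydroxymethyl group, and nothing else in 21 reacts with fluoride.

Step 14
Reactants: 22 (1S,2R,3R)-1-(4-benzyloxy-3-methoxyphenyl)-2,3-bis(hydroxymethyl)-6,8-dimethoxytetralin-7-ol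
Product: 23 (+)-8-methoxyisolariciresinol
Conditions: H2 (1 atm), 10 % Pd/C, MeOH, 25 °C
Reagents that add atoms: none
Why: Catalytic hydrogenolysis of the benzyl aryl ether frees the guaiacyl phenol, and the tetralin, the aryl methyl ethers and the three stereocentres are not affected.

**Compound list**

1 | 2,6-dimethoxyphenol | COc1cccc(OC)c1O | starting material
2 | tert-butyl(2,6-dimethoxyphenoxy)dimethylsilane | COc1cccc(OC)c1O[Si](C)(C)C(C)(C)C | intermediate
3 | (3-bromo-2,6-dimethoxyphenoxy)(tert-butyl)dimethylsilane | COc1ccc(Br)c(OC)c1O[Si](C)(C)C(C)(C)C | intermediate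
4 | [3-(tert-butyldimethylsilyloxy)-2,4-dimethoxyphenyl]lithium (not isolated) | COc1ccc([Li])c(OC)c1O[Si](C)(C)C(C)(C)C | intermediate
5 | lithium [3-(tert-butyldimethylsilyloxy)-2,4-dimethoxyphenyl]tri(propan-2-yloxy)borate (not isolated) | COc1ccc([B-](OC(C)C)(OC(C)C)OC(C)C)c(OC)c1O[Si](C)(C)C(C)(C)C.[Li+] | intermediate
6 | [3-(tert-butyldimethylsilyloxy)-2,4-dimethoxyphenyl]boronic acid | COc1ccc(B(O)O)c(OC)c1O[Si](C)(C)C(C)(C)C | intermediate
7 | coniferaldehyde, (E)-3-(4-hydroxy-3-methoxyphenyl)prop-2-enal | COc1cc(/C=C/C=O)ccc1O | starting material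
8 | (E)-3-(4-benzyloxy-3-methoxyphenyl)prop-2-enal | COc1cc(/C=C/C=O)ccc1OCc1ccccc1 | intermediate
9 | (3S)-3-(4-benzyloxy-3-methoxyphenyl)-3-[3-(tert-butyldimethylsilyloxy)-2,4-dimethoxyphenyl]propanal | COc1cc([C@@H](c2ccc(OC)c(O[Si](C)(C)C(C)(C)C)c2OC)CC=O)ccc1OCc1ccccc1 | intermediate
10 | dimethyl bromomalonate | COC(=O)C(Br)C(=O)OC | starting material
11 | dimethyl 2-[(2R,3S)-3-(4-benzyloxy-3-methoxyphenyl)-3-[3-(tert-butyldimethylsilyloxy)-2,4-dimethoxyphenyl]-1-oxopropan-2-yl]malonate (not isolated) | COc1cc([C@@H](c2ccc(OC)c(O[Si](C)(C)C(C)(C)C)c2OC)[C@@H](C=O)C(C(=O)OC)C(=O)OC)ccc1OCc1ccccc1 | intermediate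
12 | dimethyl 2-[(1S,2R)-1-(4-benzyloxy-3-methoxyphenyl)-1-[3-(tert-butyldimethylsilyloxy)-2,4-dimethoxyphenyl]-3-hydroxypropan-2-yl]malonate | COc1cc([C@@H](c2ccc(OC)c(O[Si](C)(C)C(C)(C)C)c2OC)[C@@H](CO)C(C(=O)OC)C(=O)OC)ccc1OCc1ccccc1 | intermediate
13 | dimethyl 2-[(1S,2R)-1-(4-benzyloxy-3-methoxyphenyl)-3-(tert-butyldimethylsilyloxy)-1-[3-(tert-butyldimethylsilyloxy)-2,4-dimethoxyphenyl]propan-2-yl]malonate | COc1cc([C@@H](c2ccc(OC)c(O[Si](C)(C)C(C)(C)C)c2OC)[C@@H](CO[Si](C)(C)C(C)(C)C)C(C(=O)OC)C(=O)OC)ccc1OCc1ccccc1 | intermediate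
14 | dimethyl 2-[(1S,2R)-1-(4-benzyloxy-3-methoxyphenyl)-3-(tert-butyldimethylsilyloxy)-1-(3-hydroxy-2,4-dimethoxyphenyl)propan-2-yl]malonate | COc1cc([C@@H](c2ccc(OC)c(O)c2OC)[C@@H](CO[Si](C)(C)C(C)(C)C)C(C(=O)OC)C(=O)OC)ccc1OCc1ccccc1 | intermediate
15 | formaldehyde (used as paraformaldehyde) | C=O | starting material
16 | dimethyl 2-[(1S,2R)-1-(4-benzyloxy-3-methoxyphenyl)-3-(tert-butyldimethylsilyloxy)-1-[3-hydroxy-6-(hydroxymethyl)-2,4-dimethoxyphenyl]propan-2-yl]malonate (not isolated) | COc1cc([C@@H](c2c(CO)cc(OC)c(O)c2OC)[C@@H](CO[Si](C)(C)C(C)(C)C)C(C(=O)OC)C(=O)OC)ccc1OCc1ccccc1 | intermediate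
17 | dimethyl 2-[(1S,2R)-1-(4-benzyloxy-3-methoxyphenyl)-3-(tert-butyldimethylsilyloxy)-1-(2,4-dimethoxy-6-methylidene-3-oxocyclohexa-1,4-dien-1-yl)propan-2-yl]malonate (p-quinone methide, not isolated) | COc1cc([C@@H](C2=C(OC)C(=O)C(OC)=CC2=C)[C@@H](CO[Si](C)(C)C(C)(C)C)C(C(=O)OC)C(=O)OC)ccc1OCc1ccccc1 | intermediate
18 | dimethyl (1S,2R)-1-(4-benzyloxy-3-methoxyphenyl)-2-[(tert-butyldimethylsilyloxy)methyl]-7-hydroxy-6,8-dimethoxytetralin-3,3-dicarboxylate | COc1cc([C@H]2c3c(cc(OC)c(O)c3OC)CC(C(=O)OC)(C(=O)OC)[C@@H]2CO[Si](C)(C)C(C)(C)C)ccc1OCc1ccccc1 | intermediate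
19 | methyl (1S,2R)-1-(4-benzyloxy-3-methoxyphenyl)-2-[(tert-butyldimethylsilyloxy)methyl]-7-hydroxy-6,8-dimethoxytetralin-3-carboxylate, mixture of C3 epimers | COc1cc([C@H]2c3c(cc(OC)c(O)c3OC)CC(C(=O)OC)[C@@H]2CO[Si](C)(C)C(C)(C)C)ccc1OCc1ccccc1 | intermediate
20 | methyl (1S,2R,3R)-1-(4-benzyloxy-3-methoxyphenyl)-2-[(tert-butyldimethylsilyloxy)methyl]-7-hydroxy-6,8-dimethoxytetralin-3-carboxylate | COc1cc([C@H]2c3c(cc(OC)c(O)c3OC)C[C@@H](C(=O)OC)[C@@H]2CO[Si](C)(C)C(C)(C)C)ccc1OCc1ccccc1 | intermediate
21 | (1S,2R,3R)-1-(4-benzyloxy-3-methoxyphenyl)-2-[(tert-butyldimethylsilyloxy)methyl]-3-(hydroxymethyl)-6,8-dimethoxytetralin-7-ol | COc1cc([C@H]2c3c(cc(OC)c(O)c3OC)C[C@@H](CO)[C@@H]2CO[Si](C)(C)C(C)(C)C)ccc1OCc1ccccc1 | intermediate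
22 | (1S,2R,3R)-1-(4-benzyloxy-3-methoxyphenyl)-2,3-bis(hydroxymethyl)-6,8-dimethoxytetralin-7-ol | COc1cc([C@H]2c3c(cc(OC)c(O)c3OC)C[C@@H](CO)[C@@H]2CO)ccc1OCc1ccccc1 | intermediate
23 | (+)-8-methoxyisolariciresinol, (1S,2R,3R)-1-(4-hydroxy-3-methoxyphenyl)-2,3-bis(hydroxymethyl)-6,8-dimethoxytetralin-7-ol | COc1cc([C@H]2c3c(cc(OC)c(O)c3OC)C[C@@H](CO)[C@@H]2CO)ccc1O | target

**Step count**

Total: 14 steps. Longest linear sequence: 13 steps (steps 1–3 and 5–14, from 2,6-dimethoxyphenol); step 4 is a one-step side branch.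

**Steps most likely to fail**

1. Step 9 (proposed new method). The quinone methide may be intercepted intermolecularly by a second phenoxide or by methoxide faster than the hindered tertiary malonate closes the ring, or loss of hydroxide from the benzylic alcohol may stall. The fallback sets out from 14 and splits the annulation into known operations. A phenolic Mannich reaction with dimethyl(methylidene)ammonium iodide and Et3N in CH2Cl2 aminomethylates C4a to give the Mannich base dimethyl 2-[(1S,2R)-1-(4-benzyloxy-3-methoxyphenyl)-3-(tert-butyldimethylsilyloxy)-1-[6-(dimethylaminomethyl)-3-hydroxy-2,4-dimethoxyphenyl]propan-2-yl]malonate F1. Methyl iodide in MeCN converts it into the benzyltrimethylammonium iodide F2. Warming F2 with K2CO3 in MeCN expels trimethylamine from the phenoxide, and the quinone methide 17 so formed is captured by the malonate. This is the established use of phenolic Mannich bases as quinone methide precursors for malonate alkylation, and the route is rejoined at 18.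

2. Step 11. The equilibrium may not lie on the side of the trans ester. The C8 methoxy group pushes the C1 aryl group into a pseudoaxial position, and in that half-chair the 2,3-cis ester avoids the 1,3-diaxial contact that the trans ester suffers. The fallback sets out from 19 and replaces thermodynamic control by delivery of hydrogen from the C2 side chain. Oxidation of the phenol with Ag2O gives the p-quinone methide at C4, which tautomerises under a trace of Et3N to methyl (1S,2R)-1-(4-benzyloxy-3-methoxyphenyl)-2-[(tert-butyldimethylsilyloxy)methyl]-7-hydroxy-6,8-dimethoxy-1,2-dihydronaphthalene-3-carboxylate F3. DIBAL-H reduces the ester to the allylic alcohol (1S,2R)-1-(4-benzyloxy-3-methoxyphenyl)-2-[(tert-butyldimethylsilyloxy)methyl]-3-(hydroxymethyl)-6,8-dimethoxy-1,2-dihydronaphthalen-7-ol F4, and TBAF removes the silyl group to give (1S,2R)-1-(4-benzyloxy-3-methoxyphenyl)-2,3-bis(hydroxymethyl)-6,8-dimethoxy-1,2-dihydronaphthalen-7-ol F5. Hydroxyl-directed hydrogenation of F5 with [Ir(cod)(PCy3)(py)]PF6 in CH2Cl2 should add hydrogen to C3=C4 on the face of the C2 hydroxymethyl group, which places the C3 hydroxymethyl group trans to it. The route is rejoined at 22.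

3. Step 5. Protodeboronation of the electron-rich ortho-alkoxy boronic acid and slow transfer of the hindered aryl group to rhodium may outrun conjugate addition, and hydroxide may begin to cleave the aryl silyl ether. The fallback sets out from 3 and exchanges the roles of the two aryl groups. Bromine–lithium exchange and quenching with DMF give 3-(tert-butyldimethylsilyloxy)-2,4-dimethoxybenzaldehyde F6. A Wittig reaction with (triphenylphosphoranylidene)acetaldehyde gives (E)-3-[3-(tert-butyldimethylsilyloxy)-2,4-dimethoxyphenyl]prop-2-enal F7. The same rhodium/diene catalysis, with the opposite ligand enantiomer and commercial (4-benzyloxy-3-methoxyphenyl)boronic acid (COc1cc(B(O)O)ccc1OCc1ccccc1), which has no ortho substituent, should then give the 3S aldehyde. The route is rejoined at 9.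

Further compounds
F1 | step 9 | dimethyl 2-[(1S,2R)-1-(4-benzyloxy-3-methoxyphenyl)-3-(tert-butyldimethylsilyloxy)-1-[6-(dimethylaminomethyl)-3-hydroxy-2,4-dimethoxyphenyl]propan-2-yl]malonate | COc1cc([C@@H](c2c(CN(C)C)cc(OC)c(O)c2OC)[C@@H](CO[Si](C)(C)C(C)(C)C)C(C(=O)OC)C(=O)OC)ccc1OCc1ccccc1
F2 | step 9 | [2-[(1S,2R)-1-(4-benzyloxy-3-methoxyphenyl)-2-[bis(methoxycarbonyl)methyl]-3-(tert-butyldimethylsilyloxy)propyl]-4-hydroxy-3,5-dimethoxybenzyl]trimethylammonium iodide | COc1cc([C@@H](c2c(C[N+](C)(C)C)cc(OC)c(O)c2OC)[C@@H](CO[Si](C)(C)C(C)(C)C)C(C(=O)OC)C(=O)OC)ccc1OCc1ccccc1.[I-]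
F3 | step 11 | methyl (1S,2R)-1-(4-benzyloxy-3-methoxyphenyl)-2-[(tert-butyldimethylsilyloxy)methyl]-7-hydroxy-6,8-dimethoxy-1,2-dihydronaphthalene-3-carboxylate | COc1cc([C@H]2c3c(cc(OC)c(O)c3OC)C=C(C(=O)OC)[C@@H]2CO[Si](C)(C)C(C)(C)C)ccc1OCc1ccccc1
F4 | step 11 | (1S,2R)-1-(4-benzyloxy-3-methoxyphenyl)-2-[(tert-butyldimethylsilyloxy)methyl]-3-(hydroxymethyl)-6,8-dimethoxy-1,2-dihydronaphthalen-7-ol | COc1cc([C@H]2c3c(cc(OC)c(O)c3OC)C=C(CO)[C@@H]2CO[Si](C)(C)C(C)(C)C)ccc1OCc1ccccc1
F5 | step 11 | (1S,2R)-1-(4-benzyloxy-3-methoxyphenyl)-2,3-bis(hydroxymethyl)-6,8-dimethoxy-1,2-dihydronaphthalen-7-ol | COc1cc([C@H]2c3c(cc(OC)c(O)c3OC)C=C(CO)[C@@H]2CO)ccc1OCc1ccccc1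
F6 | step 5 | 3-(tert-butyldimethylsilyloxy)-2,4-dimethoxybenzaldehyde | COc1ccc(C=O)c(OC)c1O[Si](C)(C)C(C)(C)C
F7 | step 5 | (E)-3-[3-(tert-butyldimethylsilyloxy)-2,4-dimethoxyphenyl]prop-2-enal | COc1ccc(/C=C/C=O)c(OC)c1O[Si](C)(C)C(C)(C)C
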